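In a closed flask the amounts of L, Z and Q should add up to what was charged, and the south-west run does: its readings sum to 99.1% at 4.00 min and 100% at 50.0 min. You can therefore treat that run as material passing among these three.

- south-west: L 0.50 M; G 5.3 mol%; the very flask that is asked about, followed so far
- flask: L 0.50 M; G 5.3 mol%; time 2.0 h

- south-west (time / min: Z / %, Q / %, L / %): 4.00: 17.4, 24.5, 57.2; 6.00: 25.7, 27.0, 44.9; 8.00: 34.4, 30.4, 36.2; 15.0: 46.9, 34.0, 17.7; 20.0: 51.3, 35.4, 12.6; 30.0: 54.1, 36.4, 9.1; 50.0: 55.1, 37.0, 8.2

(scatter of a reading: 0.5 percentage points)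



- amount of Z in the flask at 2.0 h, in percent of the L charged
- amount of Q in the flask at 2.0 h, in percent of the L charged

In the south-west run L levels off near 8.2%, and I take its excess over that last reading as a first-order lag. Between 4.00 min and 15.0 min this gives a rate constant of 0.149 min⁻¹. Multiplied by the time asked, it folds into one number, 17.9, the count of time constants elapsed, a Damköhler number. The excess shrinks by the factor 1.69 × 10⁻⁸, so I carry the last readings forward: Z 55.1%, Q 37.0%.

Was one number enough? The lag predicts an excess of 4.5 percentage points at 20.0 min, and the reading gives 4.4 points. The shortfall of Z gives 0.139 min⁻¹, close to the constant from L. A drift slower than the run stays unseen.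

The forecast says Z 55% and Q 37.3%, slightly above my Q: “By 2 h the relaxation is complete, so the composition should stay close to the 50 min values”.

The flask gives Z 54.9% and Q 36.8%.

    L → E (k = 7.90 × 10⁻⁵ min⁻¹)
    Q ⇌ L (k = 0.0290 min⁻¹)
    L + G ⇌ Z + G, rate k3*[L]*[G] forward; the back reaction follows from the equilibrium constant (K = 6.90, k = 0.330 L mol⁻¹ min⁻¹)
    Z + G ⇌ Q + G, rate k4*[G]*[Z] forward; the back reaction follows from the equilibrium constant (K = 0.670, k = 14.0 L mol⁻¹ min⁻¹)
    L + G ⇌ J, settled at all times (K = 1.60 L mol⁻¹)

Left for 20.0 h, this flask holds Z 54.5% and Q 36.5%. The neighbour flask starts from 0.12 M of L at the same loading, so it has a quarter of the concentration of G. Carry the lag constant over unscaled, as a trial, and the neighbour flask's number stays 17.9, which puts its L at the last south-west reading, 8.2%. At 2.0 h the neighbour flask holds L 7.96%, Z 55.0% and Q 36.8%.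

The runs are simulated with made-up constants, and the scatter is random.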